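**Retrosynthetic overview**

1. The target is released last from its bis-MOM ether by acidic methanolysis. Rings A and B are bought as benzenes, so ring C is the only ring the route forms.
2. Ring C is closed in one operation from two fragments: an aryne of ring A (triple bond C4a≡C8a, from an ortho-silylaryl triflate) takes up the oxygen of an (S)-β-silyloxy amide at C8a (bond O1–C8a), and the C4a carbanion then closes the ring on the amide carbonyl (bond C4–C4a). O1, the stereodefined C2, C3 and C4 arrive together.
3. Enabling feature: C4a and C8a are adjacent carbons of ring A that carry both bonds to ring C, and the oxygen on C5 (next to C4a, kept as OMOM) polarises the aryne so that the alkoxide goes to C8a and the carbanion at C4a sits six atoms from the carbonyl. Ring A is a phloroglucinol, so one of its three oxygens can serve as the triflate leaving group.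
4. Aryne precursor: 5-methoxyresorcinol, bis-MOM protection, three directed ortho-metalations (TMS between the two OMOM groups, then one prenyl group on each side of OMe), removal of one MOM group, triflation.
5. Chiral fragment: methyl 4-hydroxybenzoate, MOM ether, Claisen condensation with N,N-dimethylacetamide, asymmetric transfer hydrogenation (sets C2), TMS ether.

Key step: step 11

Remark on the chemistry: the target is read as the (2S)-flavanone. RuCl[(S,S)-TsDPEN](p-cymene) is assumed to reduce the β-keto amide of step 8 with the facial sense known for acetophenone, which gives the (S)-alcohol; the CIP order at the carbinol carbon (OH > aryl > CH2C(O)NMe2 > H) parallels OH > Ph > CH3 > H.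

**Route**

Step 1
Reactants: 1 5-methoxybenzene-1,3-diol (5-methoxyresorcinol)
Product: 2 1-methoxy-3,5-bis(methoxymethoxy)benzene
Conditions: MOMCl (2.5 equiv), i-Pr2NEt (3 equiv), CH2Cl2, 0 °C → rt
Reagents that add atoms: chloromethyl methyl ether (MOMCl), COCCl
Why: Both phenols are O-alkylated by the reactive α-chloro ether (Williamson-type acetal formation), which installs two equivalent directing groups for the metalations that follow.

Step 2
Reactants: 2 1-methoxy-3,5-bis(methoxymethoxy)benzene
Product: 4 [4-methoxy-2,6-bis(methoxymethoxy)phenyl]trimethylsilane, via aryllithium 3 (not isolated)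
Conditions: n-BuLi (1.2 equiv), THF, 0 °C; TMSCl (1.5 equiv), 0 °C → rt
Reagents that add atoms: chlorotrimethylsilane (TMSCl), C[Si](C)(C)Cl
Why: Directed ortho-metalation should take place at the C–H flanked by the two OMOM groups (cooperative coordination and acidification), and silylation of 3 places there the silicon group that blocks this site now and triggers the aryne later.

Step 3
Reactants: 4 [4-methoxy-2,6-bis(methoxymethoxy)phenyl]trimethylsilane
Product: 6 [4-methoxy-2,6-bis(methoxymethoxy)-3-(3-methylbut-2-en-1-yl)phenyl]trimethylsilane, via aryllithium 5 (not isolated)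
Conditions: s-BuLi (1.2 equiv), TMEDA, THF, −78 °C; CuBr·SMe2 (0.2 equiv), prenyl bromide (1.5 equiv), −78 → 0 °C
Reagents that add atoms: 1-bromo-3-methylbut-2-ene (prenyl bromide), CC(C)=CCBr
Why: With the most acidic site blocked by silicon, directed ortho-metalation can only occur at one of the two equivalent C–H bonds between OMe and OMOM, and copper-assisted allylation of 5 at the primary carbon of prenyl bromide should give the linear prenyl arene.

Step 4
Reactants: 6 [4-methoxy-2,6-bis(methoxymethoxy)-3-(3-methylbut-2-en-1-yl)phenyl]trimethylsilane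
Product: 8 [4-methoxy-2,6-bis(methoxymethoxy)-3,5-bis(3-methylbut-2-en-1-yl)phenyl]trimethylsilane, via aryllithium 7 (not isolated)
Conditions: s-BuLi (1.2 equiv), TMEDA, THF, −78 °C; CuBr·SMe2 (0.2 equiv), prenyl bromide (1.5 equiv), −78 → 0 °C
Reagents that add atoms: 1-bromo-3-methylbut-2-ene (prenyl bromide), CC(C)=CCBr
Why: The last ring C–H, again flanked by OMe and OMOM, should be lithiated at −78 °C faster than the benzylic CH2 of the prenyl group already present (directed ortho-metalation of prenylated MOM ethers is known), and the same copper-assisted allylation completes the fully substituted ring.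

Step 5
Reactants: 8 [4-methoxy-2,6-bis(methoxymethoxy)-3,5-bis(3-methylbut-2-en-1-yl)phenyl]trimethylsilane
Product: 10 3-methoxy-5-(methoxymethoxy)-2,4-bis(3-methylbut-2-en-1-yl)-6-(trimethylsilyl)phenol, via aryl silyl ether 9 (not isolated)
Conditions: TMSOTf (1.05 equiv), 2,2'-bipyridyl (3 equiv), MeCN, 0 °C; then H2O, rt
Reagents that add atoms: none
Why: The TMSOTf/2,2'-bipyridyl pair turns an aryl MOM ether into the aryl silyl ether without Brønsted acid (so the acid-labile aryl–Si bond between two oxygens and the prenyl groups should survive), and with one equivalent it should cleave mainly one of the two equivalent acetals, 9 being hydrolysed on work-up while unchanged 8 and doubly cleaved diol are separated and recycled (known non-acidic MOM cleavage).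

Step 6
Reactants: 10 3-methoxy-5-(methoxymethoxy)-2,4-bis(3-methylbut-2-en-1-yl)-6-(trimethylsilyl)phenol
Product: 11 3-methoxy-5-(methoxymethoxy)-2,4-bis(3-methylbut-2-en-1-yl)-6-(trimethylsilyl)phenyl trifluoromethanesulfonate
Conditions: Tf2O (1.2 equiv), pyridine (3 equiv), CH2Cl2, 0 °C
Reagents that add atoms: trifluoromethanesulfonic anhydride (Tf2O), O=S(=O)(OS(=O)(=O)C(F)(F)F)C(F)(F)F
Why: O-Sulfonylation of the phenol gives the ortho-silylaryl triflate, the standard fluoride-triggered aryne precursor (Kobayashi type).

Step 7
Reactants: 12 methyl 4-hydroxybenzoate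
Product: 13 methyl 4-(methoxymethoxy)benzoate
Conditions: MOMCl (1.3 equiv), i-Pr2NEt (2 equiv), CH2Cl2, 0 °C → rt
Reagents that add atoms: chloromethyl methyl ether (MOMCl), COCCl
Why: The phenol is masked as a MOM ether that is inert to enolates, fluoride and arynes and falls off together with the second MOM group in the last step.

Step 8
Reactants: 13 methyl 4-(methoxymethoxy)benzoate; 14 N,N-dimethylacetamide
Product: 16 3-[4-(methoxymethoxy)phenyl]-N,N-dimethyl-3-oxopropanamide, via lithium enolate 15 (not isolated)
Conditions: 14 (2.2 equiv), LiN(i-Pr)2 (2.2 equiv), THF, −78 °C; 13, −78 → 0 °C; AcOH quench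
Reagents that add atoms: none
Why: Crossed Claisen condensation of the amide enolate with the non-enolisable ester should stop at the β-keto amide because the product is stored as its enolate until the quench.

Step 9
Reactants: 16 3-[4-(methoxymethoxy)phenyl]-N,N-dimethyl-3-oxopropanamide
Product: 17 (3S)-3-hydroxy-3-[4-(methoxymethoxy)phenyl]-N,N-dimethylpropanamide
Conditions: RuCl[(S,S)-TsDPEN](p-cymene) (1 mol %), HCO2H/Et3N (5:2), EtOAc, 30 °C
Reagents that add atoms: none
Why: Noyori–Ikariya asymmetric transfer hydrogenation of the aryl ketone sets the future C2: the catalyst delivers hydride to the face that keeps the aryl group next to its arene ligand, which with the (S,S)-ligand is expected to give the (S)-alcohol.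

Step 10
Reactants: 17 (3S)-3-hydroxy-3-[4-(methoxymethoxy)phenyl]-N,N-dimethylpropanamide
Product: 18 (3S)-3-[4-(methoxymethoxy)phenyl]-N,N-dimethyl-3-[(trimethylsilyl)oxy]propanamide
Conditions: TMSCl (1.3 equiv), imidazole (2 equiv), CH2Cl2, 0 °C; non-aqueous work-up
Reagents that add atoms: chlorotrimethylsilane (TMSCl), C[Si](C)(C)Cl
Why: O-Silylation leaves the stereocentre untouched and removes the O–H proton, so that fluoride can later unveil the alkoxide in a proton-free flask.

Step 11
Reactants: 11 3-methoxy-5-(methoxymethoxy)-2,4-bis(3-methylbut-2-en-1-yl)-6-(trimethylsilyl)phenyl trifluoromethanesulfonate; 18 (3S)-3-[4-(methoxymethoxy)phenyl]-N,N-dimethyl-3-[(trimethylsilyl)oxy]propanamide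
Product: 22 (2S)-7-methoxy-5-(methoxymethoxy)-2-[4-(methoxymethoxy)phenyl]-6,8-bis(3-methylbut-2-en-1-yl)-2,3-dihydro-4H-chromen-4-one, via cesium alkoxide 19 (not isolated), via aryne 20 (not isolated), via cesium aminal alkoxide 21 (not isolated)
Conditions: 11 (1.0 equiv), 18 (1.3 equiv), CsF (4 equiv), 18-crown-6 (1 equiv), THF, 0 °C → rt; then AcOH (5 equiv), 0 °C, H2O
Reagents that add atoms: none
Why: Proposed new method: fluoride strips the trimethylsilyl group of 11 (loss of triflate gives aryne 20) and of 18 (giving the proton-free alkoxide 19), the alkoxide oxygen adds to C8a of the aryne and the resulting C4a carbanion adds to the amide carbonyl six atoms away to give aminal alkoxide 21, which cannot expel dimethylamide and releases the ketone only on the acetic acid quench; the closest known reaction type is the fluoride-induced annulation of arynes with salicylate esters to xanthones (phenoxide addition, then acyl capture by the aryl anion), together with the known O-arylation of aliphatic alcohols by arynes. Ring C closes by a 6-exo-trig addition of the aryl anion to the C=O, forming the C4–C4a bond directly after the O1–C8a bond in the same operation. No stereocentre is created: C2 is carried over from 18 with retention because its C–O bond is never broken, and it is shielded from base-induced retro-oxa-Michael racemisation because the C4 carbonyl stays masked as the aminal alkoxide until the medium is acidic. The step needs regioselective attack at C8a, which the inductively withdrawing OMOM group on C5 should secure (the nucleophile adds to the aryne carbon remote from it so that the charge develops at C4a next to oxygen, the usual behaviour of 3-alkoxyarynes), the other neighbour of the triple bond being only the CH2 of the C8 prenyl group. It also needs acyl capture to outrun protonation of the aryl anion, which the silyl ether (no O–H in the flask), the aprotic medium and the low acidity of the amide α-C–H are meant to secure. The prenyl double bonds cannot reach the aryne carbons for an intramolecular ene reaction, and the charged alkoxide should outcompete them intermolecularly.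

Step 12
Reactants: 22 (2S)-7-methoxy-5-(methoxymethoxy)-2-[4-(methoxymethoxy)phenyl]-6,8-bis(3-methylbut-2-en-1-yl)-2,3-dihydro-4H-chromen-4-one
Product: 23 (2S)-5-hydroxy-2-(4-hydroxyphenyl)-7-methoxy-6,8-bis(3-methylbut-2-en-1-yl)-2,3-dihydro-4H-chromen-4-one (target)
Conditions: 3 M aq. HCl/MeOH (1:10), 40 °C, stopped at full conversion
Reagents that add atoms: none
Why: Acid-catalysed methanolysis removes both MOM acetals (the one peri to the carbonyl first), a deprotection used on prenylated flavanones, and C2 should not epimerise because flavanone ring opening is a base-mediated process.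

**Compound list**

1 | 5-methoxybenzene-1,3-diol | COc1cc(O)cc(O)c1 | starting material
2 | 1-methoxy-3,5-bis(methoxymethoxy)benzene | COCOc1cc(OC)cc(OCOC)c1 | intermediate
3 | [4-methoxy-2,6-bis(methoxymethoxy)phenyl]lithium | [Li]c1c(OCOC)cc(OC)cc1OCOC | intermediate (not isolated)
4 | [4-methoxy-2,6-bis(methoxymethoxy)phenyl]trimethylsilane | COCOc1cc(OC)cc(OCOC)c1[Si](C)(C)C | intermediate
5 | [6-methoxy-2,4-bis(methoxymethoxy)-3-(trimethylsilyl)phenyl]lithium | [Li]c1c(OC)cc(OCOC)c([Si](C)(C)C)c1OCOC | intermediate (not isolated)
6 | [4-methoxy-2,6-bis(methoxymethoxy)-3-(3-methylbut-2-en-1-yl)phenyl]trimethylsilane | COCOc1cc(OC)c(CC=C(C)C)c(OCOC)c1[Si](C)(C)C | intermediate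
7 | [2-methoxy-4,6-bis(methoxymethoxy)-3-(3-methylbut-2-en-1-yl)-5-(trimethylsilyl)phenyl]lithium | [Li]c1c(OC)c(CC=C(C)C)c(OCOC)c([Si](C)(C)C)c1OCOC | intermediate (not isolated)
8 | [4-methoxy-2,6-bis(methoxymethoxy)-3,5-bis(3-methylbut-2-en-1-yl)phenyl]trimethylsilane | COCOc1c(CC=C(C)C)c(OC)c(CC=C(C)C)c(OCOC)c1[Si](C)(C)C | intermediate
9 | trimethyl{[3-methoxy-5-(methoxymethoxy)-2,4-bis(3-methylbut-2-en-1-yl)-6-(trimethylsilyl)phenyl]oxy}silane | COCOc1c(CC=C(C)C)c(OC)c(CC=C(C)C)c(O[Si](C)(C)C)c1[Si](C)(C)C | intermediate (not isolated)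
10 | 3-methoxy-5-(methoxymethoxy)-2,4-bis(3-methylbut-2-en-1-yl)-6-(trimethylsilyl)phenol | COCOc1c(CC=C(C)C)c(OC)c(CC=C(C)C)c(O)c1[Si](C)(C)C | intermediate
11 | 3-methoxy-5-(methoxymethoxy)-2,4-bis(3-methylbut-2-en-1-yl)-6-(trimethylsilyl)phenyl trifluoromethanesulfonate | COCOc1c(CC=C(C)C)c(OC)c(CC=C(C)C)c(OS(=O)(=O)C(F)(F)F)c1[Si](C)(C)C | intermediate
12 | methyl 4-hydroxybenzoate | COC(=O)c1ccc(O)cc1 | starting material
13 | methyl 4-(methoxymethoxy)benzoate | COCOc1ccc(cc1)C(=O)OC | intermediate
14 | N,N-dimethylacetamide | CC(=O)N(C)C | starting material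
15 | lithium 1-(dimethylamino)ethen-1-olate | [Li]OC(=C)N(C)C | intermediate (not isolated)
16 | 3-[4-(methoxymethoxy)phenyl]-N,N-dimethyl-3-oxopropanamide | COCOc1ccc(cc1)C(=O)CC(=O)N(C)C | intermediate
17 | (3S)-3-hydroxy-3-[4-(methoxymethoxy)phenyl]-N,N-dimethylpropanamide | O[C@H](c1ccc(OCOC)cc1)CC(=O)N(C)C | intermediate
18 | (3S)-3-[4-(methoxymethoxy)phenyl]-N,N-dimethyl-3-[(trimethylsilyl)oxy]propanamide | C[Si](C)(C)O[C@H](c1ccc(OCOC)cc1)CC(=O)N(C)C | intermediate
19 | cesium (1S)-3-(dimethylamino)-1-[4-(methoxymethoxy)phenyl]-3-oxopropan-1-olate | [Cs+].[O-][C@H](c1ccc(OCOC)cc1)CC(=O)N(C)C | intermediate (not isolated)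
20 | 3-methoxy-5-(methoxymethoxy)-2,4-bis(3-methylbut-2-en-1-yl)benzyne (triple bond between the former triflate and silyl carbons of 11) | COCOC1=C(CC=C(C)C)C(OC)=C(CC=C(C)C)C#C1 | intermediate (not isolated)
21 | cesium (2S)-4-(dimethylamino)-7-methoxy-5-(methoxymethoxy)-2-[4-(methoxymethoxy)phenyl]-6,8-bis(3-methylbut-2-en-1-yl)-3,4-dihydro-2H-chromen-4-olate (both C4 epimers) | [Cs+].COc1c(CC=C(C)C)c(OCOC)c2c(c1CC=C(C)C)O[C@H](c1ccc(OCOC)cc1)CC2([O-])N(C)C | intermediate (not isolated)
22 | (2S)-7-methoxy-5-(methoxymethoxy)-2-[4-(methoxymethoxy)phenyl]-6,8-bis(3-methylbut-2-en-1-yl)-2,3-dihydro-4H-chromen-4-one | COc1c(CC=C(C)C)c(OCOC)c2c(c1CC=C(C)C)O[C@H](c1ccc(OCOC)cc1)CC2=O | intermediate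
23 | (2S)-5-hydroxy-2-(4-hydroxyphenyl)-7-methoxy-6,8-bis(3-methylbut-2-en-1-yl)-2,3-dihydro-4H-chromen-4-one | COc1c(CC=C(C)C)c(O)c2c(c1CC=C(C)C)O[C@H](c1ccc(O)cc1)CC2=O | target

**Step count**

Total: 12 steps. Longest linear sequence: 8 steps (steps 1–6, 11, 12).

**Steps most likely to fail**

Step 11. The C4a carbanion may be protonated (by adventitious water or by transfer of an amide α-hydrogen) before it closes ring C, or the free alkoxide may lose configuration by retro-aldol cleavage before it meets the aryne. The fallback sets out from 11 and from alcohol 17 and returns at 22. Under KF/18-crown-6 in THF at 0 °C → rt, the known O–H insertion of an alcohol into an aryne should give, with the same regiochemistry and with retention, (3S)-3-[3-methoxy-5-(methoxymethoxy)-2,4-bis(3-methylbut-2-en-1-yl)phenoxy]-3-[4-(methoxymethoxy)phenyl]-N,N-dimethylpropanamide F1, in which C4a carries hydrogen. Activation of the amide with Tf2O and 2-fluoropyridine in CH2Cl2 at −78 → 0 °C should then let the only free ring position (C4a, flanked by two oxygens and para to OMe) attack the activated carbon in an intramolecular Vilsmeier–Haack-type acylation. This gives the cyclic iminium salt (2S)-N-{7-methoxy-5-(methoxymethoxy)-2-[4-(methoxymethoxy)phenyl]-6,8-bis(3-methylbut-2-en-1-yl)-2,3-dihydro-4H-chromen-4-ylidene}-N-methylmethanaminium triflate F2, which aqueous NaHCO3 should hydrolyse to 22.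

Step 5. The two equivalent acetals may be differentiated poorly, with over-cleavage to the diol. The fallback sets out from 8 and returns at 11. Excess TMSOTf/2,2'-bipyridyl followed by water should remove both MOM groups and give 5-methoxy-4,6-bis(3-methylbut-2-en-1-yl)-2-(trimethylsilyl)benzene-1,3-diol F3. One equivalent of PhNTf2 with Et3N in CH2Cl2 at 0 °C should then sulfonylate one hydroxyl, the first triflate lowering the nucleophilicity of the remaining phenoxide, to give 3-hydroxy-5-methoxy-4,6-bis(3-methylbut-2-en-1-yl)-2-(trimethylsilyl)phenyl trifluoromethanesulfonate F4. MOMCl with i-Pr2NEt protects the remaining phenol and gives 11.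

Step 12. The C6 prenyl group may cyclise onto the freed C5 hydroxyl under acid (chroman formation), or methanol or HCl may add to the trisubstituted alkenes. The fallback sets out from 22 and returns at 23. It replaces Brønsted-acid solvolysis by an acid-free acetal-to-silyl-ether exchange: excess TMSOTf/2,2'-bipyridyl in MeCN at 0 °C should give (2S)-7-methoxy-6,8-bis(3-methylbut-2-en-1-yl)-5-[(trimethylsilyl)oxy]-2-{4-[(trimethylsilyl)oxy]phenyl}-2,3-dihydro-4H-chromen-4-one F5. Neutral hydrolysis of the two aryl silyl ethers with water in THF then gives 23.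

**Further compounds**

F1 | step 11 | (3S)-3-[3-methoxy-5-(methoxymethoxy)-2,4-bis(3-methylbut-2-en-1-yl)phenoxy]-3-[4-(methoxymethoxy)phenyl]-N,N-dimethylpropanamide | COCOc1cc(O[C@H](c2ccc(OCOC)cc2)CC(=O)N(C)C)c(CC=C(C)C)c(OC)c1CC=C(C)C
F2 | step 11 | (2S)-N-{7-methoxy-5-(methoxymethoxy)-2-[4-(methoxymethoxy)phenyl]-6,8-bis(3-methylbut-2-en-1-yl)-2,3-dihydro-4H-chromen-4-ylidene}-N-methylmethanaminium triflate | C[N+](C)=C1C[C@@H](c2ccc(OCOC)cc2)Oc2c1c(OCOC)c(CC=C(C)C)c(OC)c2CC=C(C)C.[O-]S(=O)(=O)C(F)(F)F
F3 | step 5 | 5-methoxy-4,6-bis(3-methylbut-2-en-1-yl)-2-(trimethylsilyl)benzene-1,3-diol | COc1c(CC=C(C)C)c(O)c([Si](C)(C)C)c(O)c1CC=C(C)C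
F4 | step 5 | 3-hydroxy-5-methoxy-4,6-bis(3-methylbut-2-en-1-yl)-2-(trimethylsilyl)phenyl trifluoromethanesulfonate | COc1c(CC=C(C)C)c(O)c([Si](C)(C)C)c(OS(=O)(=O)C(F)(F)F)c1CC=C(C)C
F5 | step 12 | (2S)-7-methoxy-6,8-bis(3-methylbut-2-en-1-yl)-5-[(trimethylsilyl)oxy]-2-{4-[(trimethylsilyl)oxy]phenyl}-2,3-dihydro-4H-chromen-4-one | COc1c(CC=C(C)C)c(O[Si](C)(C)C)c2c(c1CC=C(C)C)O[C@H](c1ccc(O[Si](C)(C)C)cc1)CC2=O
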